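At early times I treated each flask as a bank of clocks, turning each rate constant into a time at the charged amounts.

in all of them: starting material 0.050 M; other conformer 0.0125 M; protic impurity 2.50 mM; free catalyst 0.12 mM; stray impurity 13 µM; time 3.0 d

|  | temperature |
|---|---|
| spring | 40 °C |
| dusk | 100 °C |
| autumn | 70 °C |

    free catalyst + stray impurity → spent catalyst (k1 = 47800 L mol⁻¹ h⁻¹, Ea1 = 50.0 kJ mol⁻¹)
    starting material ⇌ other conformer (K2 = 0.30, k2 = 0.388 h⁻¹, Ea2 = 95.0 kJ mol⁻¹, ΔH2 = −54.0 kJ mol⁻¹)
    starting material + target → side product (k3 = 0.147 L mol⁻¹ h⁻¹, Ea3 = 64.0 kJ mol⁻¹)
    other conformer + protic impurity → quenched substrate (k4 = 25.9 L mol⁻¹ h⁻¹, Ea4 = 47.0 kJ mol⁻¹)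
    starting material + free catalyst → free catalyst + target (k5 = 75.7 L mol⁻¹ h⁻¹, Ea5 = 63.0 kJ mol⁻¹)
    free catalyst + other conformer → free catalyst + isomer of the product (k6 = 1540 L mol⁻¹ h⁻¹, Ea6 = 44.0 kJ mol⁻¹)
    (constants at 40 °C)

- percentages count the starting material that a species holds: one side product counts as two
- constants are those at 40 °C; use the activation energies and enthalpies for any other temperature
- in a conversion other conformer counts as not yet reacted

- which flask leads in amount of target, in percent of the starting material and other conformer together charged ("all alike" within 1.5 percentage points) (spring / dusk / autumn / all alike)
- how much target is there at the end, in percent of the starting material and other conformer together charged: spring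
- how much target is there at the end, in percent of the starting material and other conformer together charged: dusk
- how much target is there at the end, in percent of the starting material and other conformer together charged: autumn

Starting material and other conformer exchange with each other, and the free catalyst turns the first into target and the second into isomer of the product. I therefore carried a branching ratio S, the rate of the step to target over the rate of the step to isomer, k_T[starting material]/(k_I[other conformer]). [free catalyst] stands in both rates and cancels. I reached S in two ways, both for autumn.

The first way took the concentrations as charged, and with the rate constants moved to 70 °C it gave 0.372. The second way let the exchange stand at equilibrium, so that S = k_T/(k_I K), which is 0.164 at 40 °C. Its temperature dependence has a single energy, the activation energy of the step to target minus that of the step to isomer minus the exchange enthalpy, 73.0 kJ mol⁻¹. That gave 1.90 for autumn, well above the first value.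

To find which way cheated, I compared two clocks in autumn. The exchange relaxes in 0.297 min, while the catalyst needs 74.1 min to consume other conformer. Because the exchange is so much faster, the charged ratio is lost almost at once, and the first way was the one that cheated.

I then took the equilibrium form for the other flasks too: 0.164 for spring and 14.9 for dusk. Of the material passing through the two catalysed steps, the share going to target came to 14.1% in spring, 65.5% in autumn and 93.7% in dusk. My reckoning stopped there. It counts target made, not target kept, since starting material also consumes target to give side product. I expected dusk to lead unless that loss reversed the order, but I committed to no final yields.

The forecast named dusk, with 12.8% for spring, 47% for dusk and 40% for autumn, and its ground was that “selectivity sets the ranking”.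

The simulation gave 12.8% for spring, 47.5% for dusk and 40.0% for autumn, so dusk led. Each side product holds one target, so target plus half the side product, over isomer of the product, reads 1.90 at the end of autumn, against S of 1.90. In a flask like autumn kept at 45 °C, S comes to 0.255, and the same reading is 0.268, with isomer of the product at 71.8%.

(The constants were drawn at random within sensible limits.)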